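**Retrosynthetic overview**

1. Ring A is numbered C1 (C=O), C2 (dienyl chain), C3 (CH2OH carbon C7 attached), C4 (OH), C5 (OH), C6 (acid side chain). Late stage: global acid deprotection; the C2–alkenyl bond by Negishi coupling on a 2-iodoenone; the C6 side chain by conjugate vinylation of a 6-methylidene enone (C6 set by protonation anti to a C4/C5 dioxolane) and cross-metathesis.
2. Key disconnection: ring A is cut at C1–C6 and C3–C4 into two three-carbon halo-aldehydes, (Z)-iodoenal 4 (C1–C2–C3 plus C7) and bromoalkenyl aldehyde 11 (C4–C5–C6). They are joined in one flask by two successive Nozaki–Hiyama–Kishi (NHK) couplings, a [3+3] annulation.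
3. Enabling feature: in ring A the oxygen-bearing carbons C1 and C4 lie 1,4 across the C2=C3 double bond. C4 is a carbinol next to vinylic C3, and C1 becomes a carbinol next to a vinylic C6 once the C6 side chain is retracted to an exocyclic methylene (2-methylene ketone retron). Both ring bonds are therefore alkenyl–carbinol bonds.
4. Ring order: carbocycle A is the only ring of the target and is closed in step 12; a dioxolane on O4/O5 is a temporary ring (steps 13 to 19).
5. Fragments: 4 from but-2-yne-1,4-diol (3 steps), 11 from 2,3-O-isopropylidene-D-glyceraldehyde (5 steps, source of C5), alkyne 17 from (R)-propylene oxide (3 steps).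

Key step: step 12

Remark: 19, 20 and 21 are carried as both C1 epimers, because this carbinol becomes the C1 carbonyl in step 14; their SMILES leave C1 undefined. 18 is drawn as the free alcohol although it is a chromium alkoxide in the flask. TBS = tert-butyldimethylsilyl, TES = triethylsilyl, TMS = trimethylsilyl; ring locants C1–C6 follow the overview.

**Route**

Step 1
Reactants: 1 but-2-yne-1,4-diol
Product: 2 4-(TBS-oxy)but-2-yn-1-ol
Conditions: NaH (1.0 equiv), THF, 0 °C; TBSCl (1.0 equiv), 23 °C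
Reagents that add atoms: tert-butyldimethylsilyl chloride, CC(C)(C)[Si](C)(C)Cl
Why: O-silylation of the monosodium alkoxide of a symmetrical diol should stop after one silyl group because only one equivalent of base is used; no stereocentre is involved.

Step 2
Reactants: 2 4-(TBS-oxy)but-2-yn-1-ol
Product: 3 4-(TBS-oxy)but-2-ynal
Conditions: MnO2, CH2Cl2, 23 °C
Reagents that add atoms: none
Why: MnO2 oxidation of a propargylic alcohol stops at the ynal and leaves the silyl ether untouched.

Step 3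
Reactants: 3 4-(TBS-oxy)but-2-ynal
Product: 4 (2Z)-4-(TBS-oxy)-3-iodobut-2-enal
Conditions: NaI, AcOH, MeCN, 0 to 23 °C
Reagents that add atoms: sodium iodide, [Na+].[I-]
Why: Conjugate hydroiodination of an ynal (iodide adds to C3, anti protonation of the allenolate) is the standard entry to (Z)-β-iodoenals, which places the formyl group and iodine cis as the later ring closure requires.

Step 4
Reactants: 5 (4R)-2,2-dimethyl-1,3-dioxolane-4-carbaldehyde
Product: 6 (4S)-4-ethynyl-2,2-dimethyl-1,3-dioxolane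
Conditions: dimethyl (1-diazo-2-oxopropyl)phosphonate, K2CO3, MeOH, 0 to 23 °C
Reagents that add atoms: dimethyl (1-diazo-2-oxopropyl)phosphonate, CC(=O)C(=[N+]=[N-])P(=O)(OC)OC
Why: Seyferth–Gilbert homologation with the Ohira–Bestmann reagent turns the aldehyde into the terminal alkyne under mild carbonate conditions, so the future C5 stereocentre taken from D-glyceraldehyde should be kept.

Step 5
Reactants: 6 (4S)-4-ethynyl-2,2-dimethyl-1,3-dioxolane
Product: 8 (4R)-4-(1-bromoethenyl)-2,2-dimethyl-1,3-dioxolane, via vinylalane 7 (not isolated)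
Conditions: i-Bu2AlH, NiCl2(dppp) (3 mol%), THF, 0 to 23 °C; then N-bromosuccinimide, 0 °C
Reagents that add atoms: N-bromosuccinimide, O=C1CCC(=O)N1Br
Why: Nickel-catalysed hydroalumination with this bisphosphine catalyst is α-selective for terminal alkynes and the internal alkenylalane is brominated with retention, a known route to 2-bromo-1-alkenes that does not touch the stereocentre.

Step 6
Reactants: 8 (4R)-4-(1-bromoethenyl)-2,2-dimethyl-1,3-dioxolane
Product: 9 (2R)-3-bromobut-3-ene-1,2-diol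
Conditions: 1 M HCl, THF, 23 °C
Reagents that add atoms: none
Why: Acid hydrolysis of the dioxolane frees the 1,2-diol without affecting the alkenyl bromide or the stereocentre.

Step 7
Reactants: 9 (2R)-3-bromobut-3-ene-1,2-diol
Product: 10 (2R)-3-bromo-1,2-bis(TES-oxy)but-3-ene
Conditions: TESCl (2.5 equiv), imidazole, CH2Cl2, 0 °C
Reagents that add atoms: triethylsilyl chloride, CC[Si](CC)(CC)Cl
Why: Imidazole-mediated silylation of both hydroxyls is routine and gives the bis-silyl ether needed for the selective oxidation.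

Step 8
Reactants: 10 (2R)-3-bromo-1,2-bis(TES-oxy)but-3-ene
Product: 11 (2R)-3-bromo-2-(TES-oxy)but-3-enal
Conditions: (COCl)2, DMSO, CH2Cl2, −78 to −40 °C; i-Pr2NEt, −78 °C; cold neutral work-up, used at once
Reagents that add atoms: none
Why: Under Swern conditions a primary triethylsilyl ether is cleaved by the chlorosulfonium salt and oxidised in situ to the aldehyde while the secondary silyl ether survives, a known selective oxidation; the hindered amine at low temperature should keep the α-silyloxy β,γ-unsaturated aldehyde from epimerising.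

Step 9
Reactants: 12 (2R)-2-methyloxirane; 13 (4-bromobut-1-yn-1-yl)trimethylsilane
Product: 15 (2R)-7-(trimethylsilyl)hept-6-yn-2-ol, via Grignard reagent 14 (not isolated)
Conditions: 13, Mg, THF; then CuI (10 mol%), 12, −30 to 0 °C; aq. NH4Cl
Reagents that add atoms: none
Why: Copper-catalysed SN2 opening of the terminal epoxide by the Grignard reagent occurs at the CH2 carbon, so the carbinol centre of (R)-propylene oxide is carried over unchanged.

Step 10
Reactants: 15 (2R)-7-(trimethylsilyl)hept-6-yn-2-ol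
Product: 16 tert-butyldimethyl{[(2R)-7-(trimethylsilyl)hept-6-yn-2-yl]oxy}silane
Conditions: TBSCl, imidazole, DMF, 23 °C
Reagents that add atoms: tert-butyldimethylsilyl chloride, CC(C)(C)[Si](C)(C)Cl
Why: Standard silylation of the secondary alcohol protects it for the hydrozirconation in step 18.

Step 11
Reactants: 16 tert-butyldimethyl{[(2R)-7-(trimethylsilyl)hept-6-yn-2-yl]oxy}silane
Product: 17 tert-butyl[(2R)-hept-6-yn-2-yloxy]dimethylsilane
Conditions: K2CO3 (cat.), MeOH, 23 °C
Reagents that add atoms: none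
Why: Carbonate-mediated methanolysis removes the alkynyl trimethylsilyl group selectively and leaves the silyl ether in place.

Step 12
Reactants: 4 (2Z)-4-(TBS-oxy)-3-iodobut-2-enal; 11 (2R)-3-bromo-2-(TES-oxy)but-3-enal
Product: 19 (4R,5S)-3-[(TBS-oxy)methyl]-6-methylidene-5-(TES-oxy)cyclohex-2-ene-1,4-diol (both C1 epimers), via chromium alkoxide adduct 18 (not isolated)
Conditions: CrCl2 (8 equiv), NiCl2 (1 mol%), degassed DMSO/THF (0.02 M), 23 °C, 4 added slowly to 11 (1.1 equiv); then NiCl2 (5 mol%), 45 °C; aq. potassium sodium tartrate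
Reagents that add atoms: none
Why: Proposed new method: two Nozaki–Hiyama–Kishi alkenylations are run as one halide-differentiated cascade, in which the electron-poor β-iodoenal 4 is metallated first (by divalent chromium with a trace of zerovalent nickel) and adds to the more electrophilic α-silyloxy aldehyde 11 to give alkoxide 18 (C3–C4), and only then, with more nickel and gentle warming, is the unactivated 2-bromoalkene turned into an alkenylchromium that attacks the C1 formyl group (C1–C6); the closest known reactions are the intermolecular NHK coupling of β-iodoenones and β-iodoenoates with aldehydes and the intramolecular NHK closure of 2-haloalkenyl aldehydes to 2-methylenecycloalkanols, here merged in one flask. Ring A closes in a 6-exo-trig mode (alkenylchromium carbon C6 onto the C1 carbonyl, oxygen exocyclic). The C4 carbinol is set in the intermolecular event by polar Felkin–Anh control from the C5 silyloxy stereocentre (4,5-anti, which is cis in the ring), while the C1 carbinol is uncontrolled and is erased in step 14. The step needs cross-coupling over homo-coupling, which the reactivity gap between the activated iodide and the plain bromide and the electrophilicity gap between the α-silyloxy aldehyde and the conjugated enal should secure, and it needs the Z geometry of C2=C3, which the Z-iodide provides because alkenylchromium formation and addition retain alkene geometry. The kinetically inert bond between trivalent chromium and O4 in 18 should keep the cis-γ-oxido enal from closing to a lactol and aromatising to a furan before the ring closure.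

Step 13
Reactants: 19 (4R,5S)-3-[(TBS-oxy)methyl]-6-methylidene-5-(TES-oxy)cyclohex-2-ene-1,4-diol
Product: 21 (4R,5S)-3-[(TBS-oxy)methyl]-4,5-(isopropylidenedioxy)-6-methylidenecyclohex-2-en-1-ol (both C1 epimers), via triol 20 (not isolated)
Conditions: PPTS, MeOH, 23 °C; evaporate; 2,2-dimethoxypropane, acetone, PPTS, 23 °C
Reagents that add atoms: 2,2-dimethoxypropane, COC(C)(C)OC
Why: Pyridinium tosylate in methanol cleaves the labile secondary triethylsilyl ether but not the primary TBS ether, and acid-catalysed ketalisation then ties the cis C4/C5 diol into a five-membered dioxolane, which leaves only the C1 hydroxyl free and should let the minor C4 epimer, whose trans diol cannot be bridged, be separated.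

Step 14
Reactants: 21 (4R,5S)-3-[(TBS-oxy)methyl]-4,5-(isopropylidenedioxy)-6-methylidenecyclohex-2-en-1-ol
Product: 22 (4R,5S)-3-[(TBS-oxy)methyl]-4,5-(isopropylidenedioxy)-6-methylidenecyclohex-2-en-1-one
Conditions: MnO2, CH2Cl2, 0 to 23 °C; used directly
Reagents that add atoms: none
Why: MnO2 oxidises the doubly allylic C1 alcohol (both epimers) to the cross-conjugated dienone under neutral conditions, which removes the uncontrolled C1 centre.

Step 15
Reactants: 22 (4R,5S)-3-[(TBS-oxy)methyl]-4,5-(isopropylidenedioxy)-6-methylidenecyclohex-2-en-1-one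
Product: 24 (4R,5S,6R)-6-allyl-3-[(TBS-oxy)methyl]-4,5-(isopropylidenedioxy)cyclohex-2-en-1-one, via silyl dienol ether 23 (not isolated)
Conditions: vinylmagnesium bromide, CuBr·SMe2 (10 mol%), TMSCl, THF, −78 °C; then aq. citric acid, THF, 0 °C
Reagents that add atoms: vinylmagnesium bromide, C=C[Mg]Br
Why: Copper-catalysed conjugate addition with silyl chloride trapping should occur only at the unhindered exocyclic methylene (the ring β-carbon C3 is fully substituted), and kinetic protonation of the silyl dienol ether at C6 from the face opposite the cis-fused dioxolane sets C6 (R) with the allyl group cis to both oxygens.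

Step 16
Reactants: 24 (4R,5S,6R)-6-allyl-3-[(TBS-oxy)methyl]-4,5-(isopropylidenedioxy)cyclohex-2-en-1-one; 25 tert-butyl 2-methylprop-2-enoate
Product: 26 tert-butyl (2E)-4-[(4R,5S,6R)-3-[(TBS-oxy)methyl]-4,5-(isopropylidenedioxy)-1-oxocyclohex-2-en-6-yl]-2-methylbut-2-enoate
Conditions: 25 (10 equiv), second-generation Hoveyda–Grubbs catalyst (5 mol%), CH2Cl2, 40 °C
Reagents that add atoms: none
Why: Olefin cross-metathesis of a terminal alkene with a methacrylate ester is a known route to (E)-2-methylenoates; only the monosubstituted allyl double bond is reactive and the trisubstituted product forms as the thermodynamic E isomer.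

Step 17
Reactants: 26 tert-butyl (2E)-4-[(4R,5S,6R)-3-[(TBS-oxy)methyl]-4,5-(isopropylidenedioxy)-1-oxocyclohex-2-en-6-yl]-2-methylbut-2-enoate
Product: 27 tert-butyl (2E)-4-[(4R,5S,6R)-3-[(TBS-oxy)methyl]-2-iodo-4,5-(isopropylidenedioxy)-1-oxocyclohex-2-en-6-yl]-2-methylbut-2-enoate
Conditions: I2, pyridine/CH2Cl2 (1:1), 23 °C
Reagents that add atoms: iodine, II
Why: Iodine with pyridine α-iodinates cyclic enones through conjugate addition of pyridine, iodination of the enolate and elimination, which puts iodine at C2, the only vinylic α-position, without a base strong enough to epimerise C6.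

Step 18
Reactants: 17 tert-butyl[(2R)-hept-6-yn-2-yloxy]dimethylsilane; 27 tert-butyl (2E)-4-[(4R,5S,6R)-3-[(TBS-oxy)methyl]-2-iodo-4,5-(isopropylidenedioxy)-1-oxocyclohex-2-en-6-yl]-2-methylbut-2-enoate
Product: 30 tert-butyl (2E)-4-[(4R,5S,6R)-3-[(TBS-oxy)methyl]-2-[(1E,6R)-6-(TBS-oxy)hept-1-en-1-yl]-4,5-(isopropylidenedioxy)-1-oxocyclohex-2-en-6-yl]-2-methylbut-2-enoate, via alkenylzirconocene 28 (not isolated), via alkenylzinc chloride 29 (not isolated)
Conditions: 17, Cp2Zr(H)Cl, THF, 23 °C; ZnCl2, THF, 0 °C; then 27, Pd(PPh3)4 (5 mol%), THF/DMF, 23 °C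
Reagents that add atoms: none
Why: syn-Hydrozirconation of the terminal alkyne gives the (E)-alkenylzirconocene, which is transmetallated to zinc and coupled with the 2-iodoenone under Negishi conditions (zerovalent palladium) with retention of alkene geometry, a known neutral way to alkenylate 2-iodoenones.

Step 19
Reactants: 30 tert-butyl (2E)-4-[(4R,5S,6R)-3-[(TBS-oxy)methyl]-2-[(1E,6R)-6-(TBS-oxy)hept-1-en-1-yl]-4,5-(isopropylidenedioxy)-1-oxocyclohex-2-en-6-yl]-2-methylbut-2-enoate
Product: 31 pestallic acid I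
Conditions: TFA/CH2Cl2/H2O (10:10:1), 0 to 23 °C
Reagents that add atoms: none
Why: Aqueous trifluoroacetic acid cleaves the tert-butyl ester, the dioxolane and both silyl ethers in one acid-mediated global deprotection; no base is used, so the β-hydroxy ketone and the C6 centre should not be disturbed.

**Compound list**

1 | but-2-yne-1,4-diol | OCC#CCO | starting material
2 | 4-[(tert-butyldimethylsilyl)oxy]but-2-yn-1-ol | CC(C)(C)[Si](C)(C)OCC#CCO | intermediate
3 | 4-[(tert-butyldimethylsilyl)oxy]but-2-ynal | CC(C)(C)[Si](C)(C)OCC#CC=O | intermediate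
4 | (2Z)-4-[(tert-butyldimethylsilyl)oxy]-3-iodobut-2-enal | O=C/C=C(\I)CO[Si](C)(C)C(C)(C)C | intermediate
5 | (4R)-2,2-dimethyl-1,3-dioxolane-4-carbaldehyde (2,3-O-isopropylidene-D-glyceraldehyde) | CC1(C)OC[C@H](C=O)O1 | starting material
6 | (4S)-4-ethynyl-2,2-dimethyl-1,3-dioxolane | CC1(C)OC[C@H](C#C)O1 | intermediate
7 | diisobutyl{1-[(4R)-2,2-dimethyl-1,3-dioxolan-4-yl]ethenyl}alane | CC1(C)OC[C@H](C(=C)[Al](CC(C)C)CC(C)C)O1 | intermediate
8 | (4R)-4-(1-bromoethenyl)-2,2-dimethyl-1,3-dioxolane | CC1(C)OC[C@H](C(Br)=C)O1 | intermediate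
9 | (2R)-3-bromobut-3-ene-1,2-diol | OC[C@H](C(Br)=C)O | intermediate
10 | (2R)-3-bromo-1,2-bis[(triethylsilyl)oxy]but-3-ene | CC[Si](CC)(CC)OC[C@H](C(Br)=C)O[Si](CC)(CC)CC | intermediate
11 | (2R)-3-bromo-2-[(triethylsilyl)oxy]but-3-enal | O=C[C@H](C(Br)=C)O[Si](CC)(CC)CC | intermediate
12 | (2R)-2-methyloxirane | C[C@@H]1CO1 | starting material
13 | (4-bromobut-1-yn-1-yl)trimethylsilane | C[Si](C)(C)C#CCCBr | starting material
14 | [4-(trimethylsilyl)but-3-yn-1-yl]magnesium bromide | C[Si](C)(C)C#CCC[Mg]Br | intermediate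
15 | (2R)-7-(trimethylsilyl)hept-6-yn-2-ol | C[Si](C)(C)C#CCCC[C@@H](C)O | intermediate
16 | tert-butyldimethyl{[(2R)-7-(trimethylsilyl)hept-6-yn-2-yl]oxy}silane | C[Si](C)(C)C#CCCC[C@@H](C)O[Si](C)(C)C(C)(C)C | intermediate
17 | tert-butyl[(2R)-hept-6-yn-2-yloxy]dimethylsilane | C#CCCC[C@@H](C)O[Si](C)(C)C(C)(C)C | intermediate
18 | (2Z,4R,5R)-6-bromo-3-{[(tert-butyldimethylsilyl)oxy]methyl}-4-hydroxy-5-[(triethylsilyl)oxy]hepta-2,6-dienal (chromium alkoxide in the flask) | O=C/C=C(CO[Si](C)(C)C(C)(C)C)\[C@@H](O)[C@@H](O[Si](CC)(CC)CC)C(Br)=C | intermediate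
19 | (4R,5S)-3-{[(tert-butyldimethylsilyl)oxy]methyl}-6-methylidene-5-[(triethylsilyl)oxy]cyclohex-2-ene-1,4-diol (both C1 epimers) | C=C1C(O)C=C(CO[Si](C)(C)C(C)(C)C)[C@@H](O)[C@H]1O[Si](CC)(CC)CC | intermediate
20 | (4R,5S)-3-{[(tert-butyldimethylsilyl)oxy]methyl}-6-methylidenecyclohex-2-ene-1,4,5-triol (both C1 epimers) | C=C1C(O)C=C(CO[Si](C)(C)C(C)(C)C)[C@@H](O)[C@H]1O | intermediate
21 | (4R,5S)-3-{[(tert-butyldimethylsilyl)oxy]methyl}-4,5-(isopropylidenedioxy)-6-methylidenecyclohex-2-en-1-ol (both C1 epimers) | C=C1C(O)C=C(CO[Si](C)(C)C(C)(C)C)[C@H]2OC(C)(C)O[C@@H]12 | intermediate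
22 | (4R,5S)-3-{[(tert-butyldimethylsilyl)oxy]methyl}-4,5-(isopropylidenedioxy)-6-methylidenecyclohex-2-en-1-one | C=C1C(=O)C=C(CO[Si](C)(C)C(C)(C)C)[C@H]2OC(C)(C)O[C@@H]12 | intermediate
23 | (4R,5S)-6-allyl-3-{[(tert-butyldimethylsilyl)oxy]methyl}-4,5-(isopropylidenedioxy)-1-[(trimethylsilyl)oxy]cyclohexa-1(6),2-diene | C=CCC1=C(O[Si](C)(C)C)C=C(CO[Si](C)(C)C(C)(C)C)[C@H]2OC(C)(C)O[C@@H]12 | intermediate
24 | (4R,5S,6R)-6-allyl-3-{[(tert-butyldimethylsilyl)oxy]methyl}-4,5-(isopropylidenedioxy)cyclohex-2-en-1-one | C=CC[C@H]1C(=O)C=C(CO[Si](C)(C)C(C)(C)C)[C@H]2OC(C)(C)O[C@@H]12 | intermediate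
25 | tert-butyl 2-methylprop-2-enoate | C=C(C)C(=O)OC(C)(C)C | starting material
26 | tert-butyl (2E)-4-[(4R,5S,6R)-3-{[(tert-butyldimethylsilyl)oxy]methyl}-4,5-(isopropylidenedioxy)-1-oxocyclohex-2-en-6-yl]-2-methylbut-2-enoate | C/C(=C\C[C@H]1C(=O)C=C(CO[Si](C)(C)C(C)(C)C)[C@H]2OC(C)(C)O[C@@H]12)C(=O)OC(C)(C)C | intermediate
27 | tert-butyl (2E)-4-[(4R,5S,6R)-3-{[(tert-butyldimethylsilyl)oxy]methyl}-2-iodo-4,5-(isopropylidenedioxy)-1-oxocyclohex-2-en-6-yl]-2-methylbut-2-enoate | C/C(=C\C[C@H]1C(=O)C(I)=C(CO[Si](C)(C)C(C)(C)C)[C@H]2OC(C)(C)O[C@@H]12)C(=O)OC(C)(C)C | intermediate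
28 | chlorobis(cyclopentadienyl)[(1E,6R)-6-[(tert-butyldimethylsilyl)oxy]hept-1-en-1-yl]zirconium | Cl[Zr](/C=C/CCC[C@@H](C)O[Si](C)(C)C(C)(C)C)(C1C=CC=C1)C1C=CC=C1 | intermediate
29 | [(1E,6R)-6-[(tert-butyldimethylsilyl)oxy]hept-1-en-1-yl]zinc chloride | Cl[Zn]/C=C/CCC[C@@H](C)O[Si](C)(C)C(C)(C)C | intermediate
30 | tert-butyl (2E)-4-[(4R,5S,6R)-3-{[(tert-butyldimethylsilyl)oxy]methyl}-2-[(1E,6R)-6-[(tert-butyldimethylsilyl)oxy]hept-1-en-1-yl]-4,5-(isopropylidenedioxy)-1-oxocyclohex-2-en-6-yl]-2-methylbut-2-enoate | C/C(=C\C[C@H]1C(=O)C(/C=C/CCC[C@@H](C)O[Si](C)(C)C(C)(C)C)=C(CO[Si](C)(C)C(C)(C)C)[C@H]2OC(C)(C)O[C@@H]12)C(=O)OC(C)(C)C | intermediate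
31 | pestallic acid I | C/C(=C\C[C@H]1C(=O)C(/C=C/CCC[C@@H](C)O)=C(CO)[C@@H](O)[C@H]1O)C(=O)O | target

**Step count and risks**

Total: 19 steps. Longest linear sequence: 13 steps (from 5: steps 4–8, then 12–19).

Steps most likely to fail:

1. Step 12 (proposed new method). What may go wrong: activation of the bromide of 11 before the cross-coupling, or attack of the alkenylchromium of 4 on the formyl group of another molecule of 4, leading to homo-coupling and oligomers; poor facial selectivity at C4; lactol closure of the intermediate and aromatisation to a furan; Z-to-E isomerisation of 4 before coupling. Fallback (known chemistry, stepwise), setting out from 4 and returning at 21: the formyl group of 4 is masked (trimethyl orthoformate, PPTS, MeOH) as tert-butyl{[(2Z)-2-iodo-4,4-dimethoxybut-2-en-1-yl]oxy}dimethylsilane F1; an ordinary intermolecular NHK coupling of F1 with 11 (CrCl2, cat. NiCl2, 23 °C, the iodide reacting before the bromide) gives the allylic alcohol (3R,4R,5Z)-2-bromo-5-{[(tert-butyldimethylsilyl)oxy]methyl}-7,7-dimethoxy-3-[(triethylsilyl)oxy]hepta-1,5-dien-4-ol F2; silylation (TESOTf, 2,6-lutidine) gives the bis-silyl ether (3R,4R,5Z)-2-bromo-5-{[(tert-butyldimethylsilyl)oxy]methyl}-7,7-dimethoxy-3,4-bis[(triethylsilyl)oxy]hepta-1,5-diene F3; mild acetal hydrolysis (oxalic acid on wet silica) gives (2Z,4R,5R)-6-bromo-3-{[(tert-butyldimethylsilyl)oxy]methyl}-4,5-bis[(triethylsilyl)oxy]hepta-2,6-dienal F4, whose protected O4 cannot close to a lactol; an intramolecular NHK ring closure (CrCl2, cat. NiCl2, high dilution) gives (4R,5S)-3-{[(tert-butyldimethylsilyl)oxy]methyl}-6-methylidene-4,5-bis[(triethylsilyl)oxy]cyclohex-2-en-1-ol F5; the conditions of step 13 then remove both triethylsilyl groups and return to the route at 21.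

2. Step 15. What may go wrong: poor facial selectivity in the protonation at C6, or loss of the C5 oxygen by β-elimination from the enolate and aromatisation of the base-sensitive dienone. Fallback, setting out from 22 and returning at 26 (C6 is set by hydroboration, not protonation, and steps 15 and 16 are bypassed): Luche reduction (NaBH4, CeCl3·7H2O, MeOH, −78 °C) should give, by hydride attack opposite the dioxolane, (1S,4R,5S)-3-{[(tert-butyldimethylsilyl)oxy]methyl}-4,5-(isopropylidenedioxy)-6-methylidenecyclohex-2-en-1-ol F6; hydroboration of the exocyclic methylene with 9-BBN from the open face, followed in the same flask by Suzuki–Miyaura coupling with tert-butyl (2E)-3-iodo-2-methylprop-2-enoate (Pd(dppf)Cl2, AsPh3, Cs2CO3, DMF/H2O), gives tert-butyl (2E)-4-[(1S,4R,5S,6S)-3-{[(tert-butyldimethylsilyl)oxy]methyl}-1-hydroxy-4,5-(isopropylidenedioxy)cyclohex-2-en-6-yl]-2-methylbut-2-enoate F7; Dess–Martin oxidation of F7 returns to the route at 26.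

3. Step 19. What may go wrong: acid-promoted dehydration of the β-hydroxy ketone and aromatisation, or ionisation at the allylic C4 carbinol, during the forcing cleavage of the tert-butyl ester. Fallback, setting out from 24 and returning at 31 (a fluoride-labile ester, so that strong acid is never needed): cross-metathesis of 24 with 2-(trimethylsilyl)ethyl 2-methylprop-2-enoate gives 2-(trimethylsilyl)ethyl (2E)-4-[(4R,5S,6R)-3-{[(tert-butyldimethylsilyl)oxy]methyl}-4,5-(isopropylidenedioxy)-1-oxocyclohex-2-en-6-yl]-2-methylbut-2-enoate F8; iodination as in step 17 gives the 2-iodoenone F9; Negishi coupling with 17 as in step 18 gives the silyl-protected dienone ester F10; TASF (DMF, 0 °C) removes the silylethyl ester and both silyl ethers to give the dioxolane acid (2E)-4-[(4R,5S,6R)-3-(hydroxymethyl)-2-[(1E,6R)-6-hydroxyhept-1-en-1-yl]-4,5-(isopropylidenedioxy)-1-oxocyclohex-2-en-6-yl]-2-methylbut-2-enoic acid F11; aqueous acetic acid (40 °C) then removes the dioxolane and gives 31.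

Further compounds
F1 | step 12 | tert-butyl{[(2Z)-2-iodo-4,4-dimethoxybut-2-en-1-yl]oxy}dimethylsilane | COC(OC)/C=C(\I)CO[Si](C)(C)C(C)(C)C
F2 | step 12 | (3R,4R,5Z)-2-bromo-5-{[(tert-butyldimethylsilyl)oxy]methyl}-7,7-dimethoxy-3-[(triethylsilyl)oxy]hepta-1,5-dien-4-ol | COC(OC)/C=C(CO[Si](C)(C)C(C)(C)C)\[C@@H](O)[C@@H](O[Si](CC)(CC)CC)C(Br)=C
F3 | step 12 | (3R,4R,5Z)-2-bromo-5-{[(tert-butyldimethylsilyl)oxy]methyl}-7,7-dimethoxy-3,4-bis[(triethylsilyl)oxy]hepta-1,5-diene | COC(OC)/C=C(CO[Si](C)(C)C(C)(C)C)\[C@@H](O[Si](CC)(CC)CC)[C@@H](O[Si](CC)(CC)CC)C(Br)=C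
F4 | step 12 | (2Z,4R,5R)-6-bromo-3-{[(tert-butyldimethylsilyl)oxy]methyl}-4,5-bis[(triethylsilyl)oxy]hepta-2,6-dienal | O=C/C=C(CO[Si](C)(C)C(C)(C)C)\[C@@H](O[Si](CC)(CC)CC)[C@@H](O[Si](CC)(CC)CC)C(Br)=C
F5 | step 12 | (4R,5S)-3-{[(tert-butyldimethylsilyl)oxy]methyl}-6-methylidene-4,5-bis[(triethylsilyl)oxy]cyclohex-2-en-1-ol (both C1 epimers) | C=C1C(O)C=C(CO[Si](C)(C)C(C)(C)C)[C@@H](O[Si](CC)(CC)CC)[C@H]1O[Si](CC)(CC)CC
F6 | step 15 | (1S,4R,5S)-3-{[(tert-butyldimethylsilyl)oxy]methyl}-4,5-(isopropylidenedioxy)-6-methylidenecyclohex-2-en-1-ol | C=C1[C@@H](O)C=C(CO[Si](C)(C)C(C)(C)C)[C@H]2OC(C)(C)O[C@@H]12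
F7 | step 15 | tert-butyl (2E)-4-[(1S,4R,5S,6S)-3-{[(tert-butyldimethylsilyl)oxy]methyl}-1-hydroxy-4,5-(isopropylidenedioxy)cyclohex-2-en-6-yl]-2-methylbut-2-enoate | C/C(=C\C[C@H]1[C@@H](O)C=C(CO[Si](C)(C)C(C)(C)C)[C@H]2OC(C)(C)O[C@@H]12)C(=O)OC(C)(C)C
F8 | step 19 | 2-(trimethylsilyl)ethyl (2E)-4-[(4R,5S,6R)-3-{[(tert-butyldimethylsilyl)oxy]methyl}-4,5-(isopropylidenedioxy)-1-oxocyclohex-2-en-6-yl]-2-methylbut-2-enoate | C/C(=C\C[C@H]1C(=O)C=C(CO[Si](C)(C)C(C)(C)C)[C@H]2OC(C)(C)O[C@@H]12)C(=O)OCC[Si](C)(C)C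
F9 | step 19 | 2-(trimethylsilyl)ethyl (2E)-4-[(4R,5S,6R)-3-{[(tert-butyldimethylsilyl)oxy]methyl}-2-iodo-4,5-(isopropylidenedioxy)-1-oxocyclohex-2-en-6-yl]-2-methylbut-2-enoate | C/C(=C\C[C@H]1C(=O)C(I)=C(CO[Si](C)(C)C(C)(C)C)[C@H]2OC(C)(C)O[C@@H]12)C(=O)OCC[Si](C)(C)C
F10 | step 19 | 2-(trimethylsilyl)ethyl (2E)-4-[(4R,5S,6R)-3-{[(tert-butyldimethylsilyl)oxy]methyl}-2-[(1E,6R)-6-[(tert-butyldimethylsilyl)oxy]hept-1-en-1-yl]-4,5-(isopropylidenedioxy)-1-oxocyclohex-2-en-6-yl]-2-methylbut-2-enoate | C/C(=C\C[C@H]1C(=O)C(/C=C/CCC[C@@H](C)O[Si](C)(C)C(C)(C)C)=C(CO[Si](C)(C)C(C)(C)C)[C@H]2OC(C)(C)O[C@@H]12)C(=O)OCC[Si](C)(C)C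
F11 | step 19 | (2E)-4-[(4R,5S,6R)-3-(hydroxymethyl)-2-[(1E,6R)-6-hydroxyhept-1-en-1-yl]-4,5-(isopropylidenedioxy)-1-oxocyclohex-2-en-6-yl]-2-methylbut-2-enoic acid | C/C(=C\C[C@H]1C(=O)C(/C=C/CCC[C@@H](C)O)=C(CO)[C@H]2OC(C)(C)O[C@@H]12)C(=O)O
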